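## Retrosynthetic overview

- The target comes from a 2'-O-allyl isoflavone by one reductive cascade: transfer hydrogenation with dynamic kinetic resolution sets C3 as R, the C4 oxygen leaves through a para-quinone methide, and the allyl group is cleaved in the same flask.
- Ring C of that isoflavone is closed through a 2-hydroxyisoflavanone, itself formed by a Lewis-acid 1,2-shift of a fully prenylated chalcone epoxide (the net 2,3-aryl migration that isoflavone synthase performs).
- The chalcone epoxide comes from Claisen–Schmidt condensation and enone epoxidation of a prenylated bis-MOM acetophenone with an O-allyl chromene aldehyde.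
- The chromene aldehyde comes from 2,4-dihydroxybenzaldehyde and 3-methylbut-2-enal by ortho-quinone methide formation and oxa-6π electrocyclisation; the ketone comes from C-prenylation of 2,4-dihydroxyacetophenone.
- Ring order: the dimethylpyran ring on ring B first, then the pyranone ring C; rings A and B are the two resorcinol starting materials.

Assumption: 1-bromo-3-methylbut-2-ene and 3-methylbut-2-enal are taken as cheap catalogue chemicals; the epoxide of step 5 is used as the racemate because its stereocentres are erased in step 6.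

## Route

Step 1
Reactants: 1 2,4-dihydroxyacetophenone; 2 1-bromo-3-methylbut-2-ene (prenyl bromide)
Product: 3 1-[2,4-dihydroxy-3-(3-methylbut-2-enyl)phenyl]ethanone
Conditions: KOH (10% aq), 0 °C → rt
Reagents that add atoms: none
Why: Friedel–Crafts-type C-alkylation of the resorcinol dianion in water, where the carbon between the two phenoxide oxygens is the most nucleophilic site and solvation of the oxygens disfavours O-alkylation, so the 3-prenyl isomer is the main product and is separated from 5-prenyl and O-prenyl by-products by chromatography.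

Step 2
Reactants: 3 1-[2,4-dihydroxy-3-(3-methylbut-2-enyl)phenyl]ethanone
Product: 4 1-[2,4-bis(methoxymethoxy)-3-(3-methylbut-2-enyl)phenyl]ethanone
Conditions: NaH, DMF, 0 °C → rt
Reagents that add atoms: chloromethyl methyl ether (MOMCl), COCCl
Why: Williamson-type acetal ether formation in which NaH deprotonates both phenols, including the hydrogen-bonded one next to the acetyl group, so that free phenoxides cannot divert the later aldol and nucleophilic epoxidation.

Step 3
Reactants: 5 2,4-dihydroxybenzaldehyde; 6 3-methylbut-2-enal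
Product: 8 5-hydroxy-2,2-dimethyl-2H-chromene-6-carbaldehyde, via ortho-quinone methide 7 (not isolated)
Conditions: pyridine, 120 °C (sealed tube)
Reagents that add atoms: none
Why: Knoevenagel-type condensation of the enal at the doubly activated carbon between the two hydroxyls gives an ortho-quinone methide dienone that closes by oxa-6π electrocyclisation through the free, non-chelated oxygen (the ring closure by which prenylated phenols are thought to become chromenes in the plant), which gives the angular 5-hydroxy chromene.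

Step 4
Reactants: 8 5-hydroxy-2,2-dimethyl-2H-chromene-6-carbaldehyde
Product: 9 2,2-dimethyl-5-(prop-2-enyloxy)-2H-chromene-6-carbaldehyde
Conditions: K2CO3, DMF, 60 °C
Reagents that add atoms: allyl bromide, C=CCBr
Why: Williamson ether synthesis on the chelated phenol, with allyl chosen because it survives base, peroxide, BF3 and methanolic HCl and later keeps the ring B oxygen from closing a benzofuran or a pterocarpan.

Step 5
Reactants: 4 1-[2,4-bis(methoxymethoxy)-3-(3-methylbut-2-enyl)phenyl]ethanone; 9 2,2-dimethyl-5-(prop-2-enyloxy)-2H-chromene-6-carbaldehyde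
Product: 11 rac-[2,4-bis(methoxymethoxy)-3-(3-methylbut-2-enyl)phenyl]{trans-3-[2,2-dimethyl-5-(prop-2-enyloxy)-2H-chromen-6-yl]oxiran-2-yl}methanone, via chalcone 10 (not isolated)
Conditions: KOH, EtOH, rt; then 30% H2O2, 0 °C → rt
Reagents that add atoms: hydrogen peroxide, OO
Why: Claisen–Schmidt condensation gives the (E)-chalcone and the hydroperoxide anion then adds only to the electron-poor enone (Weitz–Scheffer epoxidation), leaving the prenyl, allyl and chromene double bonds untouched; the trans epoxide is racemic, which does not matter because both of its stereocentres are destroyed in step 6.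

Step 6
Reactants: 11 rac-trans chalcone epoxide
Product: 14 7-hydroxy-8-(3-methylbut-2-enyl)-3-[2,2-dimethyl-5-(prop-2-enyloxy)-2H-chromen-6-yl]-4H-chromen-4-one, via formyl deoxybenzoin 12 (not isolated), via 2-hydroxyisoflavanone 13 (not isolated)
Conditions: BF3·OEt2 (20 mol%), CH2Cl2, −20 °C; then 2 M HCl, MeOH, 45 °C
Reagents that add atoms: none
Why: BF3 opens the epoxide at the benzylic carbon, which the 2,4-dioxygenated ring B stabilises strongly, and a semipinacol (House–Meinwald) 1,2-acyl shift gives the α-formyl deoxybenzoin, i.e. the net 2,3-aryl migration of the chalcone skeleton; methanolic HCl then unmasks the ring A phenols, the ortho phenol adds to the aldehyde to give the 2-hydroxyisoflavanone lactol, and dehydration closes ring C as the chromone, while the allyl ether stops ring B from forming a benzofuran.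

Step 7
Reactants: 14 7-hydroxy-8-(3-methylbut-2-enyl)-3-[2,2-dimethyl-5-(prop-2-enyloxy)-2H-chromen-6-yl]-4H-chromen-4-one
Product: 19 6-[(3R)-7-hydroxy-8-(3-methylbut-2-enyl)-3,4-dihydro-2H-chromen-3-yl]-2,2-dimethyl-2H-chromen-5-ol, via isoflavanone 15 (not isolated), via cis-isoflavan-4-ol 16 (not isolated), via para-quinone methide 17 (not isolated), via allyl ether 18 (not isolated)
Conditions: RuCl[(R,R)-TsDPEN](p-cymene) (5 mol%), HCO2H/Et3N (5:2), EtOAc, 40 → 60 °C; then Pd(PPh3)4 (5 mol%), 40 °C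
Reagents that add atoms: none
Why: Noyori–Ikariya asymmetric transfer hydrogenation reduces the chromone C=C, the isoflavanone racemises through its enol, and dynamic kinetic resolution with the (R,R) ligand gives the cis-(3R,4R) alcohol, which fixes C3 as R; the benzylic C4–O bond, activated by the para 7-hydroxyl, then ionises to the para-quinone methide and takes up hydride without touching C3, and Pd(PPh3)4 uses the formate already present to cleave the primary allyl ether (Tsuji–Trost deallylation), the prenyl and chromene olefins being inert to all three operations.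

## Compound list

1 | 2,4-dihydroxyacetophenone | CC(=O)c1ccc(O)cc1O | starting material
2 | 1-bromo-3-methylbut-2-ene (prenyl bromide) | CC(C)=CCBr | starting material
3 | 1-[2,4-dihydroxy-3-(3-methylbut-2-enyl)phenyl]ethanone | CC(=O)c1ccc(O)c(CC=C(C)C)c1O | intermediate
4 | 1-[2,4-bis(methoxymethoxy)-3-(3-methylbut-2-enyl)phenyl]ethanone | CC(=O)c1ccc(OCOC)c(CC=C(C)C)c1OCOC | intermediate
5 | 2,4-dihydroxybenzaldehyde | O=Cc1ccc(O)cc1O | starting material
6 | 3-methylbut-2-enal | CC(C)=CC=O | starting material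
7 | 2-hydroxy-3-(3-methylbut-2-enylidene)-4-oxocyclohexa-1,5-diene-1-carbaldehyde (ortho-quinone methide, reactive geometry drawn) | O=CC1=C(O)/C(=C/C=C(C)C)C(=O)C=C1 | intermediate
8 | 5-hydroxy-2,2-dimethyl-2H-chromene-6-carbaldehyde | O=Cc1ccc2c(c1O)C=CC(C)(C)O2 | intermediate
9 | 2,2-dimethyl-5-(prop-2-enyloxy)-2H-chromene-6-carbaldehyde | O=Cc1ccc2c(c1OCC=C)C=CC(C)(C)O2 | intermediate
10 | (E)-1-[2,4-bis(methoxymethoxy)-3-(3-methylbut-2-enyl)phenyl]-3-[2,2-dimethyl-5-(prop-2-enyloxy)-2H-chromen-6-yl]prop-2-en-1-one | COCOc1ccc(C(=O)/C=C/c2ccc3c(c2OCC=C)C=CC(C)(C)O3)c(OCOC)c1CC=C(C)C | intermediate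
11 | rac-[2,4-bis(methoxymethoxy)-3-(3-methylbut-2-enyl)phenyl]{trans-3-[2,2-dimethyl-5-(prop-2-enyloxy)-2H-chromen-6-yl]oxiran-2-yl}methanone (racemate; the 2S,3R enantiomer is drawn) | COCOc1ccc(C(=O)[C@H]2O[C@@H]2c2ccc3c(c2OCC=C)C=CC(C)(C)O3)c(OCOC)c1CC=C(C)C | intermediate
12 | 3-[2,4-bis(methoxymethoxy)-3-(3-methylbut-2-enyl)phenyl]-2-[2,2-dimethyl-5-(prop-2-enyloxy)-2H-chromen-6-yl]-3-oxopropanal (α-formyl deoxybenzoin, racemic and enolisable) | COCOc1ccc(C(=O)C(C=O)c2ccc3c(c2OCC=C)C=CC(C)(C)O3)c(OCOC)c1CC=C(C)C | intermediate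
13 | 2,7-dihydroxy-3-[2,2-dimethyl-5-(prop-2-enyloxy)-2H-chromen-6-yl]-8-(3-methylbut-2-enyl)-2,3-dihydro-4H-chromen-4-one (2-hydroxyisoflavanone, diastereomer mixture) | OC1Oc2c(CC=C(C)C)c(O)ccc2C(=O)C1c1ccc2c(c1OCC=C)C=CC(C)(C)O2 | intermediate
14 | 7-hydroxy-8-(3-methylbut-2-enyl)-3-[2,2-dimethyl-5-(prop-2-enyloxy)-2H-chromen-6-yl]-4H-chromen-4-one | O=c1c(-c2ccc3c(c2OCC=C)C=CC(C)(C)O3)coc2c(CC=C(C)C)c(O)ccc12 | intermediate
15 | 7-hydroxy-8-(3-methylbut-2-enyl)-3-[2,2-dimethyl-5-(prop-2-enyloxy)-2H-chromen-6-yl]-2,3-dihydro-4H-chromen-4-one (C3 epimerises freely) | O=C1c2ccc(O)c(CC=C(C)C)c2OCC1c1ccc2c(c1OCC=C)C=CC(C)(C)O2 | intermediate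
16 | (3R,4R)-3-[2,2-dimethyl-5-(prop-2-enyloxy)-2H-chromen-6-yl]-8-(3-methylbut-2-enyl)-3,4-dihydro-2H-chromene-4,7-diol (cis) | CC(C)=CCc1c(O)ccc2c1OC[C@@H](c1ccc3c(c1OCC=C)C=CC(C)(C)O3)[C@H]2O | intermediate
17 | (3R)-3-[2,2-dimethyl-5-(prop-2-enyloxy)-2H-chromen-6-yl]-8-(3-methylbut-2-enyl)-2,3-dihydro-7H-chromen-7-one (para-quinone methide) | O=C1C=CC2=C[C@H](c3ccc4c(c3OCC=C)C=CC(C)(C)O4)COC2=C1CC=C(C)C | intermediate
18 | (3R)-3-[2,2-dimethyl-5-(prop-2-enyloxy)-2H-chromen-6-yl]-8-(3-methylbut-2-enyl)-3,4-dihydro-2H-chromen-7-ol | CC(C)=CCc1c(O)ccc2c1OC[C@@H](c1ccc3c(c1OCC=C)C=CC(C)(C)O3)C2 | intermediate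
19 | 6-[(3R)-7-hydroxy-8-(3-methylbut-2-enyl)-3,4-dihydro-2H-chromen-3-yl]-2,2-dimethyl-2H-chromen-5-ol | CC(C)=CCc1c(O)ccc2c1OC[C@@H](c1ccc3c(c1O)C=CC(C)(C)O3)C2 | target

## Step count and risks

Total step count: 7. Longest linear sequence: 5 steps (1, 2, 5, 6, 7).

Steps most likely to fail:

**Step 6.** The benzylic cation may be captured by the neighbouring MOM ether oxygen of ring A, which after loss of the MOM cation gives a 3-hydroxyflavanone instead of the acyl shift; the formyl group may also be lost. The fallback switches that oxygen off as a sulfonate and closes ring C under base instead of acid. It sets out from 3 and comes back at 14.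
- Selective methoxymethylation of the non-chelated hydroxyl of 3 (MOMCl, K2CO3, acetone) gives 1-[2-hydroxy-4-(methoxymethoxy)-3-(3-methylbut-2-enyl)phenyl]ethanone F1.
- Claisen–Schmidt condensation with 9 (KOH, EtOH) gives the 2'-hydroxychalcone F2.
- TsCl and K2CO3 in acetone give the 2'-tosyloxychalcone F3.
- H2O2/NaOH gives the racemic trans-epoxide F4.
- BF3·OEt2 in CH2Cl2 gives the tosyloxy formyl deoxybenzoin F5; the electron-poor sulfonate oxygen cannot compete with the acyl shift.
- KOH in MeOH cleaves the sulfonate and, after acidification, the freed phenol closes ring C to the 7-O-MOM isoflavone F6.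
- Brief HCl/MeOH removes the MOM group and gives 14.

**Step 7.** The free 7-hydroxy chromone may be reduced slowly, and the acid-triggered deoxygenation may stall at 16 or eliminate to the achiral isoflav-3-ene. The fallback triggers the quinone methide under base with borohydride as the hydride source. It sets out from 16, isolated by running the ruthenium reduction at 40 °C only, and comes back at 18.
- Ac2O/pyridine gives the diacetate F7.
- K2CO3 and NaBH4 in MeOH–THF at 0 °C cleave the aryl acetate; the phenoxide expels the benzylic acetate to give 17, which borohydride reduces at once to 18.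
- Isolated 18 is deallylated with Pd(PPh3)4 and HCO2H/Et3N as in step 7.

**Step 1.** Direct C-prenylation gives modest yield and mixed regiochemistry. The fallback delivers the prenyl group by sigmatropic rearrangement. It sets out from 1 and comes back at 3.
- O-Alkylation of the non-chelated hydroxyl with 3-chloro-3-methylbut-1-yne (K2CO3, KI, acetone) gives 1-[2-hydroxy-4-(2-methylbut-3-yn-2-yloxy)phenyl]ethanone F8.
- Semihydrogenation (H2, Pd/CaCO3 poisoned with Pb(OAc)2, quinoline) gives 1-[2-hydroxy-4-(2-methylbut-3-en-2-yloxy)phenyl]ethanone F9.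
- Aromatic Claisen rearrangement (N,N-diethylaniline, 130 °C) moves the group to the carbon between the two oxygens with allylic transposition and gives 3.

## Further compounds

F1 | step 6 | 1-[2-hydroxy-4-(methoxymethoxy)-3-(3-methylbut-2-enyl)phenyl]ethanone | CC(=O)c1ccc(OCOC)c(CC=C(C)C)c1O
F2 | step 6 | (E)-1-[2-hydroxy-4-(methoxymethoxy)-3-(3-methylbut-2-enyl)phenyl]-3-[2,2-dimethyl-5-(prop-2-enyloxy)-2H-chromen-6-yl]prop-2-en-1-one | COCOc1ccc(C(=O)/C=C/c2ccc3c(c2OCC=C)C=CC(C)(C)O3)c(O)c1CC=C(C)C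
F3 | step 6 | 2-{(E)-3-[2,2-dimethyl-5-(prop-2-enyloxy)-2H-chromen-6-yl]prop-2-enoyl}-5-(methoxymethoxy)-6-(3-methylbut-2-enyl)phenyl 4-methylbenzenesulfonate | COCOc1ccc(C(=O)/C=C/c2ccc3c(c2OCC=C)C=CC(C)(C)O3)c(OS(=O)(=O)c4ccc(C)cc4)c1CC=C(C)C
F4 | step 6 | rac-2-({trans-3-[2,2-dimethyl-5-(prop-2-enyloxy)-2H-chromen-6-yl]oxiran-2-yl}carbonyl)-5-(methoxymethoxy)-6-(3-methylbut-2-enyl)phenyl 4-methylbenzenesulfonate (one enantiomer drawn) | COCOc1ccc(C(=O)[C@H]2O[C@@H]2c2ccc3c(c2OCC=C)C=CC(C)(C)O3)c(OS(=O)(=O)c4ccc(C)cc4)c1CC=C(C)C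
F5 | step 6 | 2-{2-[2,2-dimethyl-5-(prop-2-enyloxy)-2H-chromen-6-yl]-3-oxopropanoyl}-5-(methoxymethoxy)-6-(3-methylbut-2-enyl)phenyl 4-methylbenzenesulfonate | COCOc1ccc(C(=O)C(C=O)c2ccc3c(c2OCC=C)C=CC(C)(C)O3)c(OS(=O)(=O)c4ccc(C)cc4)c1CC=C(C)C
F6 | step 6 | 7-(methoxymethoxy)-8-(3-methylbut-2-enyl)-3-[2,2-dimethyl-5-(prop-2-enyloxy)-2H-chromen-6-yl]-4H-chromen-4-one | COCOc1ccc2c(=O)c(-c3ccc4c(c3OCC=C)C=CC(C)(C)O4)coc2c1CC=C(C)C
F7 | step 7 | (3R,4R)-7-acetoxy-3-[2,2-dimethyl-5-(prop-2-enyloxy)-2H-chromen-6-yl]-8-(3-methylbut-2-enyl)-3,4-dihydro-2H-chromen-4-yl acetate | CC(C)=CCc1c(OC(C)=O)ccc2c1OC[C@@H](c1ccc3c(c1OCC=C)C=CC(C)(C)O3)[C@H]2OC(C)=O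
F8 | step 1 | 1-[2-hydroxy-4-(2-methylbut-3-yn-2-yloxy)phenyl]ethanone | CC(=O)c1ccc(OC(C)(C)C#C)cc1O
F9 | step 1 | 1-[2-hydroxy-4-(2-methylbut-3-en-2-yloxy)phenyl]ethanone | CC(=O)c1ccc(OC(C)(C)C=C)cc1O
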